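Assumption: compound 14 has no stereocentre and no stereogenic double bond, so the demand for a single enantiomer is met by the constitution alone; the one chiral intermediate (epoxide 13) is carried as the racemate because both of its stereocentres are erased in the last step.

Ring atoms are numbered as in the target throughout: C1 carbonyl, C2 hydroxyl, C3 henicosyl, C4 carbonyl, C5 methoxyl, C6 hydrogen.

## The problem

Compound 14 is a 1,4-benzoquinone with four oxygens and one unbranched C21 chain on a single six-membered ring: carbonyls at C1 and C4, a free hydroxyl at C2, the henicosyl group at C3, a methoxyl at C5 and the only ring hydrogen at C6. No ring has to be built if the synthesis starts from a benzene, so the work lies in joining the saturated chain to the ring through one C(sp2)–C(sp3) bond and in placing the oxygens. There is no stereocentre, and every selectivity question is regiochemical: which ring carbons are oxidised, and how the hydroxyl next to the chain is told apart from the methyl ether across the ring. The C5 methoxyl is a vinylogous ester that hydroxide and amines displace by addition–elimination, the C2 hydroxyl is a vinylogous acid, and the quinone is degraded by strong base, reductants and soft nucleophiles; the quinone should therefore appear late and see only cold, weakly basic or acidic media. The long chain makes every intermediate waxy and poorly soluble in water and in neat methanol, which limits aqueous oxidants and electrolysis media. The feature that opens the route shows when the oxygens at C2 and C4 are taken away: what remains is the 5-alkylresorcinol monomethyl ether 8, in which C4, between the chain carbon C3 and the methoxy carbon C5, lies para to the phenol oxygen on C1. A phenol is oxidised at its para position, so C4 can be oxygenated directly, and in the resulting methoxyquinone C2 is the one ring CH para to the methoxyl and so the site where nucleophilic oxygen enters.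

## Retrosynthesis

**14 from 13.** The hydroxyl oxygen of 14 is bridged back from C2 to C3, which turns the enol into the C2–C3 epoxide 13; no carbon–carbon bond is cut. The neighbouring cuts at this oxygen are worse: displacing a C2 leaving group with hydroxide would also attack the C5 methoxyl, and carrying the C2 oxygen from the aromatic stage would give a benzene with three oxygens that must be told apart. Compound 13 is an isomer of 14, so nothing is gained in size, but the oxygen now comes from a reaction whose regiochemistry is understood. The forward step must open the epoxide in acid and remove a proton; only C2 carries hydrogen, so the hydroxyl can only end up there.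

**13 from 12.** Both C–O bonds of the epoxide are cut, which leaves the methoxyquinone 12. Epoxidising one stage earlier, on ketal 11, was weighed and set aside as the main line. In 11 the only carbonyl is C1, which the C5 methoxyl weakens as an acceptor, and the peroxide would have to attack C3, a fully substituted carbon next to the ketal. In 12 the C4 carbonyl is free, is not in conjugation with the methoxyl lone pair, and activates C2, an unhindered CH. The precursor has one oxygen fewer. The forward reaction must be a nucleophilic epoxidation mild enough to spare a methoxyquinone.

**12 from 11.** The C4 carbonyl is traced back to a dimethyl ketal. One C4–O bond is cleaved by water in the forward sense. Against oxidising 8 straight to 12 with a stoichiometric radical oxidant in water, the ketal is what an oxidation in methanol delivers, it is not oxidised further, and it tolerates the base formed at a cathode. The oxidation level is unchanged. The forward reaction is a hydrolysis in dilute acid that must leave the C5 enol ether alone.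

**11 from 8 and 9.** Both C4–O bonds of 11 are cut and the ring is re-aromatised, which leads to phenol 8 and two molecules of methanol 9, with the 4-methoxyphenol 10 lying between them. Oxygenating C4 by metalation or by formylation and oxidative rearrangement would need several steps and would have to find the most hindered ring position; the anodic route uses the innate reactivity of the phenol and no reagent but current. Precursor 8 has only two oxygens and belongs to a routinely made compound class. The forward reaction must trap the phenoxonium ion at C4 and not at C2 or C6, and must stay on the two-electron path.

**8 from 7.** The phenol O–H is traced to an O–CH3 bond, which leads to the symmetrical dimethyl ether 7. Symmetry means it does not matter which methyl is removed, whereas a differentiated 3-hydroxy-5-methoxy building block would need a protecting group through the olefination. The forward reaction is a thiolate demethylation that stops after one methyl.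

**7 from 6, 6 from 4 and 5, 5 from 3, 3 from 1 and 2.** The chain is cut between its first and second carbon, drawn as the double bond of alkene 6. This leads to 3,5-dimethoxybenzaldehyde 4 and ylide 5, made from phosphonium salt 3, itself from 1-bromoicosane 1 and triphenylphosphine 2. The aldehyde carbon becomes the first chain carbon, so the commodity C20 bromide suffices; a cut at the aryl–CH2 bond would need a C21 halide and a cross-coupling. The alkene geometry is irrelevant because hydrogenation to 7 follows. The forward steps are a Wittig olefination with a non-stabilised ylide and a hydrogenation.

## Roads not taken

**Alternative 1:** The ring itself is cut at C3–C4, C1–C2 and C1–C6. C4, C5 and C6 come from the alkenyl carbene complex A2, C2 and C3 from the alkynylboronate A3, and C1 from a carbonyl ligand. The Dötz benzannulation would give phenol A1 with boron next to the new hydroxyl and the chain next to the carbene-derived carbon; oxidation of the 4-methoxyphenol unit to the quinone and of the C–B bond to the C2 hydroxyl would finish the synthesis.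
- Merits: every oxygen is placed by the way the ring is built, not by the innate preference of an oxidation. The hydroxyl arrives as a C–B bond that needs only mild oxidation. On paper the linear sequence is no longer than the chosen one and perhaps shorter.
- Weak points: chromium is stoichiometric. A2 is an α-alkoxyvinyl carbene complex, electron-rich and less robust than the usual partners. A3 needs a C23 terminal alkyne that must be made from a non-commodity C21 halide. The order of the two final oxidations must avoid the ortho-quinone of the intermediate catechol.
- Comparison: in regiochemical certainty this road is better. The chosen plan sets against it commodity starting materials, no stoichiometric transition metal and current as the oxidant; it pays with a dependence on the para preference of a phenol oxidation.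

**Alternative 2:** The C4–C5 ring bond is cut and, further back, the bonds around a squarate core. Cyclobutenone A5, made by adding a metallated methoxyacetylene to the more electrophilic carbonyl of cyclobutenedione A6, is heated. Four-electron ring opening gives an enynyl ketene whose ketene carbon (C4) bonds to the methoxy-bearing alkyne carbon (C5), and hydrogen transfer in the resulting diradical gives quinone A4 (Moore ring expansion). Acid then removes the tert-butyl group.
- Merits: the substitution pattern is written into A5. The quinone appears at the right oxidation level without an external oxidant. The two oxygens that must be told apart are distinct from the start. The sequence is shorter than the chosen one, about five steps from a squaric ester.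
- Weak points: the enynyl ketene can close to the six-membered quinone or to a five-membered alkylidene cyclopentenedione depending on the alkyne terminus, and an oxygen-substituted terminus is not the safest case. The acetylide must be generated from a volatile, unstable precursor. The acid normally used to collapse the first squarate adduct to A6 threatens the tert-butyl ether. The chain enters as a C21 organometallic, again from a non-commodity halide.
- Comparison: this road is shorter and its regiochemical logic is cleaner. The chosen plan sets against it that each of its steps belongs to a reaction type with close precedent on alkylresorcinols and alkylquinones, that no cryogenic organometallic step follows the chain attachment, and that its starting materials are cheap.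

**Alternative 3:** C1–C6 and C2–C3 are cut, which divides the ring into the α-diketone A8 (C3 to C6 with the chain) and dimethyl oxalate A9 (C1 and C2). A double Claisen condensation, in which the methyl and the methylene enolate of A8 each acylate one oxalate carbon, would give a cyclohexanetetraone whose stable tautomer is the dihydroxyquinone A7. A selective O-methylation at C5 would complete the synthesis.
- Merits: ring and oxidation pattern arise in one condensation from acyclic material without any oxidant. On paper it is the shortest road, two steps from A8.
- Weak points: A8 is not available and needs its own synthesis. Unsymmetrical 1,2-diketones undergo self-aldol condensation under the base the Claisen reaction needs. The final methylation must choose the C5 hydroxyl over the C2 hydroxyl of A7, two vinylogous acids that differ only in the neighbouring chain, so a mixture with the regioisomer and the dimethyl ether is to be expected.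
- Comparison: in step count this alternative wins if both steps work. The chosen plan sets against it that the methyl ether is carried in from the starting material and the hydroxyl is introduced last at a site fixed by the polarisation of the quinone, so the two oxygens never have to be told apart.

Key step: step 5

## Route

Step 1
Reactants: 1 1-bromoicosane; 2 triphenylphosphine
Product: 3 icosyltriphenylphosphonium bromide
Conditions: PPh3 (1.1 equiv), MeCN, reflux, 48 h; trituration with Et2O
Reagents that add atoms: none
Why: SN2 quaternisation of triphenylphosphine by a primary alkyl bromide; the salt should crystallise on cooling or on trituration.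

Step 2
Reactants: 3 icosyltriphenylphosphonium bromide; 4 3,5-dimethoxybenzaldehyde
Product: 6 1-(henicos-1-en-1-yl)-3,5-dimethoxybenzene (Z/E mixture; mainly Z), via icosylidenetriphenylphosphorane 5 (not isolated)
Conditions: n-BuLi (1.05 equiv), THF, 0 °C; then 4, 0 °C to rt
Reagents that add atoms: none
Why: Wittig olefination: deprotonation of 3 gives the non-stabilised ylide 5, which adds to the aryl aldehyde and collapses through the oxaphosphetane to the alkene and triphenylphosphine oxide; the Z/E ratio does not matter because the double bond is hydrogenated next.

Step 3
Reactants: 6 1-(henicos-1-en-1-yl)-3,5-dimethoxybenzene
Product: 7 1-henicosyl-3,5-dimethoxybenzene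
Conditions: H2 (1 atm), 10% Pd/C, EtOAc, rt
Reagents that add atoms: none
Why: Heterogeneous catalytic hydrogenation of a disubstituted styrene-type alkene; the arene and the aryl methyl ethers are inert at one atmosphere and room temperature.

Step 4
Reactants: 7 1-henicosyl-3,5-dimethoxybenzene
Product: 8 3-henicosyl-5-methoxyphenol
Conditions: NaSEt (4 equiv), DMF, 140 °C; aq. HCl work-up
Reagents that add atoms: none
Why: SN2 demethylation of an aryl methyl ether by ethanethiolate; the phenoxide left by the first cleavage makes the second aryloxide a much poorer leaving group, so the reaction should stop at the monomethyl ether, and the symmetry of 7 allows only one product.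

Step 5
Reactants: 8 3-henicosyl-5-methoxyphenol; 9 methanol
Product: 11 5-henicosyl-3,4,4-trimethoxycyclohexa-2,5-dien-1-one, via 3-henicosyl-4,5-dimethoxyphenol 10 (not isolated)
Conditions: undivided cell, Pt anode and Pt cathode, constant current (ca. 5 mA cm⁻², 4–4.5 F mol⁻¹), LiClO4 (0.1 M), 2,6-lutidine (2 equiv), MeOH–THF 3:1, 15 °C; NaHCO3 work-up
Reagents that add atoms: methanol (compound 9, also co-solvent), CO
Why: Two-electron anodic oxidation of phenol 8 with loss of a proton gives a phenoxonium ion with positive charge at C2, C4 and C6; methanol adds at C4 and the adduct tautomerises to the 4-methoxyphenol 10. Compound 10 is oxidised more easily than 8, so it is converted at once into a second phenoxonium ion, now an oxocarbenium ion at C4, which methanol can only trap ipso to give the 4,4-dimethoxy dienone 11; four faradays per mole are consumed and the released protons are reduced to hydrogen at the cathode. The closest known reaction type is the anodic methoxylation of para-unsubstituted phenols and of 4-methoxyphenols to quinone monoketals in methanol, with the iodine(III) oxidation of phenols in methanol as its chemical counterpart. Two C4–O bonds are formed, no ring is closed and no stereocentre is created. The selectivity needed is para over ortho capture in the first methoxylation: the C5 methoxyl stabilises the cation at all three positions and does not discriminate, so the preference must come from the larger LUMO coefficient at the para carbon of a phenoxonium ion and from the greater stability of the cross-conjugated para dienone, against the hindrance at C4 from its two neighbours. The second methoxylation has no regiochemical freedom. A neutral electrolyte with a hindered pyridine buffer and a dilute solution favour the two-electron path over phenoxyl radical coupling, THF keeps the waxy substrate dissolved, and 11 is neither oxidised further nor harmed by the methoxide formed at the cathode.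

Step 6
Reactants: 11 5-henicosyl-3,4,4-trimethoxycyclohexa-2,5-dien-1-one
Product: 12 2-henicosyl-6-methoxy-1,4-benzoquinone
Conditions: 1 M aq. HCl, THF, rt
Reagents that add atoms: water, O
Why: Acid-catalysed hydrolysis of a quinone monoketal through the C4 oxocarbenium ion, driven by formation of the conjugated quinone; the C5 enol ether of a methoxyquinone should not be hydrolysed by dilute acid at room temperature.

Step 7
Reactants: 12 2-henicosyl-6-methoxy-1,4-benzoquinone
Product: 13 rac-(1S,6R)-1-henicosyl-3-methoxy-7-oxabicyclo[4.1.0]hept-3-ene-2,5-dione (the C2–C3 epoxide of 12 in target numbering)
Conditions: 30% aq. H2O2, Na2CO3, THF–EtOH, 0 °C, short contact time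
Reagents that add atoms: hydrogen peroxide, OO
Why: Weitz–Scheffer nucleophilic epoxidation: hydroperoxide adds to C2, the unhindered β-carbon of the C4(=O)–C3=C2 enone, and the enolate closes onto oxygen at C3 with loss of hydroxide; the C5=C6 bond is a vinylogous ester and should not react, and the two new stereocentres form as a racemic pair whose cis ring fusion is the only one possible and which step 8 erases.

Step 8
Reactants: 13 rac-(1S,6R)-1-henicosyl-3-methoxy-7-oxabicyclo[4.1.0]hept-3-ene-2,5-dione
Product: 14 2-hydroxy-3-henicosyl-5-methoxy-1,4-benzoquinone
Conditions: conc. H2SO4, CH2Cl2 (two-phase, vigorous stirring), 0 °C, brief; then ice–water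
Reagents that add atoms: none
Why: Acid-catalysed isomerisation of a 2-alkyl epoxyquinone to the 3-alkyl-2-hydroxyquinone, the reaction type by which 2-methyl-1,4-naphthoquinone oxide gives 2-hydroxy-3-methyl-1,4-naphthoquinone: the protonated epoxide opens, the C2 proton is lost and the resulting enol is the hydroxyquinone; only C2 carries hydrogen, so the hydroxyl can only end up there, and both stereocentres disappear.

## Compound list

1 | 1-bromoicosane | CCCCCCCCCCCCCCCCCCCCBr | starting material
2 | triphenylphosphine | c1ccc(cc1)P(c1ccccc1)c1ccccc1 | starting material
3 | icosyltriphenylphosphonium bromide | CCCCCCCCCCCCCCCCCCCC[P+](c1ccccc1)(c1ccccc1)c1ccccc1.[Br-] | intermediate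
4 | 3,5-dimethoxybenzaldehyde | COc1cc(C=O)cc(OC)c1 | starting material
5 | icosylidenetriphenylphosphorane (ylide; not isolated) | CCCCCCCCCCCCCCCCCCCC=P(c1ccccc1)(c1ccccc1)c1ccccc1 | intermediate
6 | 1-(henicos-1-en-1-yl)-3,5-dimethoxybenzene (Z/E mixture; Z isomer drawn) | CCCCCCCCCCCCCCCCCCC/C=C\c1cc(OC)cc(OC)c1 | intermediate
7 | 1-henicosyl-3,5-dimethoxybenzene | CCCCCCCCCCCCCCCCCCCCCc1cc(OC)cc(OC)c1 | intermediate
8 | 3-henicosyl-5-methoxyphenol | CCCCCCCCCCCCCCCCCCCCCc1cc(O)cc(OC)c1 | intermediate
9 | methanol | CO | starting material
10 | 3-henicosyl-4,5-dimethoxyphenol (not isolated) | CCCCCCCCCCCCCCCCCCCCCc1cc(O)cc(OC)c1OC | intermediate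
11 | 5-henicosyl-3,4,4-trimethoxycyclohexa-2,5-dien-1-one | CCCCCCCCCCCCCCCCCCCCCC1=CC(=O)C=C(OC)C1(OC)OC | intermediate
12 | 2-henicosyl-6-methoxy-1,4-benzoquinone | CCCCCCCCCCCCCCCCCCCCCC1=CC(=O)C=C(OC)C1=O | intermediate
13 | rac-(1S,6R)-1-henicosyl-3-methoxy-7-oxabicyclo[4.1.0]hept-3-ene-2,5-dione (racemic; cis-fused; one enantiomer drawn) | CCCCCCCCCCCCCCCCCCCCC[C@]12O[C@H]1C(=O)C=C(OC)C2=O | intermediate
14 | 2-hydroxy-3-henicosyl-5-methoxy-1,4-benzoquinone (achiral) | CCCCCCCCCCCCCCCCCCCCCC1=C(O)C(=O)C=C(OC)C1=O | target

## Step count and risks

Total steps: 8. Longest linear sequence: 8 steps, from 1-bromoicosane 1 to 14; compounds 2, 4 and 9 are purchased and enter at steps 1, 2 and 5.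

**Step 5 (key step).** The likeliest failure is capture of the phenoxonium ion by methanol at C2 or C6 instead of C4, since C4 is the most hindered of the three activated positions; the resulting ortho-quinol ethers would dimerise. A second failure mode is drift onto the one-electron path, with phenoxyl radical coupling. A third is coating of the anode by the waxy substrate, which stalls the electrolysis. The fallback sets out from 8 and comes back at 12: Teuber oxidation with Fremy's salt in a buffered two-phase medium (aqueous phosphate and CH2Cl2 with a phase-transfer catalyst) should convert the phenol directly into the para-quinone. Ketal 11 and step 6 are bypassed, and no compound outside the list is made (F0).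

**Step 7.** The likeliest failure is base-induced degradation of the methoxyquinone before or after epoxidation: displacement of the C5 methoxyl by hydroxide or hydroperoxide through addition–elimination, or oxidative ring cleavage by excess peroxide. The fallback sets out from 11 and comes back at 13, and epoxidises before the quinone is unmasked. The base-stable ketal is treated with tert-butyl hydroperoxide and benzyltrimethylammonium hydroxide in THF to give rac-6-henicosyl-4,5,5-trimethoxy-7-oxabicyclo[4.1.0]hept-3-en-2-one F1, and dilute aqueous acid in THF then hydrolyses the ketal to 13. This epoxidation should be slower, because the only carbonyl is the methoxyl-weakened one and the attacked carbon is fully substituted, but the substrate tolerates long exposure to base.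

**Step 8.** The likeliest failure is acyl migration in the opened epoxy ketone, which contracts the ring instead of losing the C2 proton; a second is cleavage of the vinylogous methyl ester during the quench of the strong acid. The fallback sets out from 12 and comes back at 14 by Thiele–Winter acetoxylation. Acetic anhydride with catalytic H2SO4 (or BF3·OEt2) should add acetate at C2, para to the methoxyl, and give 3-henicosyl-5-methoxybenzene-1,2,4-triyl triacetate F2. Methanolic HCl under nitrogen then gives 3-henicosyl-5-methoxybenzene-1,2,4-triol F3, which air or aqueous FeCl3 should oxidise to 14.

## Further compounds

F0 | step 5 | none | none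
F1 | step 7 | rac-6-henicosyl-4,5,5-trimethoxy-7-oxabicyclo[4.1.0]hept-3-en-2-one (racemic; cis-fused) | CCCCCCCCCCCCCCCCCCCCC[C@]12O[C@H]1C(=O)C=C(OC)C2(OC)OC
F2 | step 8 | 3-henicosyl-5-methoxybenzene-1,2,4-triyl triacetate | CCCCCCCCCCCCCCCCCCCCCc1c(OC(C)=O)c(OC(C)=O)cc(OC)c1OC(C)=O
F3 | step 8 | 3-henicosyl-5-methoxybenzene-1,2,4-triol | CCCCCCCCCCCCCCCCCCCCCc1c(O)c(O)cc(OC)c1O
A1 | alternative 1 | 3-henicosyl-4,5-dimethoxy-2-(4,4,5,5-tetramethyl-1,3,2-dioxaborolan-2-yl)phenol | CCCCCCCCCCCCCCCCCCCCCc1c(B2OC(C)(C)C(C)(C)O2)c(O)cc(OC)c1OC
A2 | alternative 1 | pentacarbonyl[methoxy(1-methoxyethenyl)carbene]chromium(0) | C=C(OC)C(OC)=[Cr](=C=O)(=C=O)(=C=O)(=C=O)=C=O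
A3 | alternative 1 | 4,4,5,5-tetramethyl-2-(tricos-1-yn-1-yl)-1,3,2-dioxaborolane | CCCCCCCCCCCCCCCCCCCCCC#CB1OC(C)(C)C(C)(C)O1
A4 | alternative 2 | 2-tert-butoxy-3-henicosyl-5-methoxy-1,4-benzoquinone | CCCCCCCCCCCCCCCCCCCCCC1=C(OC(C)(C)C)C(=O)C=C(OC)C1=O
A5 | alternative 2 | 3-tert-butoxy-2-henicosyl-4-hydroxy-4-(methoxyethynyl)cyclobut-2-en-1-one (racemic) | CCCCCCCCCCCCCCCCCCCCCC1=C(OC(C)(C)C)C(O)(C#COC)C1=O
A6 | alternative 2 | 3-tert-butoxy-4-henicosylcyclobut-3-ene-1,2-dione | CCCCCCCCCCCCCCCCCCCCCC1=C(OC(C)(C)C)C(=O)C1=O
A7 | alternative 3 | 2,5-dihydroxy-3-henicosyl-1,4-benzoquinone | CCCCCCCCCCCCCCCCCCCCCC1=C(O)C(=O)C=C(O)C1=O
A8 | alternative 3 | pentacosane-2,3-dione | CCCCCCCCCCCCCCCCCCCCCCC(=O)C(C)=O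
A9 | alternative 3 | dimethyl oxalate | COC(=O)C(=O)OC
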